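The earlier runs and the new flask are calculated for substances that don't exist; scatter was added.

3 questions stood on one flask, and I had 2 earlier runs to answer them from.

all flasks: gas 29 mM (held)

| charge | solid substrate | remark | time |
|---|---|---|---|
| red | 0.050 M | run made earlier |  |
| teal | 0.075 M | run made earlier |  |
| flask | 0.10 M |  | 2.0 h |

| run | time / min | target / % |
|---|---|---|
| red | 10.0 | 0.7 |
| red | 30.0 | 5.5 |
| red | 60.0 | 19.4 |
| red | 80.0 | 29.4 |
| red | 120 | 46.1 |
| teal | 10.0 | 0 |
| teal | 20.0 | 1.7 |
| teal | 30.0 | 4.2 |
| teal | 60.0 | 12.6 |
| teal | 120 | 30.2 |

(standard deviation of a reading: 0.5 percentage points)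

1. how much target there is at 2.0 h, in percent of the solid substrate charged
2. the change that raises the amount of target at 2.0 h, in percent of the solid substrate charged most ("none" if none brings more than 2 percentage points) (epsilon / alpha / theta / eta / none)
3. amount of target at 2.0 h, in percent of the solid substrate charged, after eta

- epsilon: doubling the saturation concentration of gas, all else as stated
- alpha: doubling the solubility of the solid substrate, all else as stated
- theta: doubling the transfer coefficient of the gas, all else as stated
- eta: doubling the dissolution coefficient of the solid substrate, all else as stated

- solid substrate is a solid; its amount is given per volume of the solution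
- at the start none of the solid substrate is in solution
- at the start none of the gas is in solution

I turned the percentages into concentrations. At 120 min, [target] stood at 23.1 mM in the red run and 22.6 mM in the teal run, although teal was charged with more solid substrate. So I read the late slope of [target] in each run:

red: 0.223 mM min⁻¹
teal: 0.220 mM min⁻¹
r = 0.221 mM min⁻¹

I called r the charge-free rate: the late rise of [target] per minute, which these runs show as pseudo-zero-order in the charge. Then I built my flask up in layers.

Main step, running from the first minute:

r × time = 26.5 mM, or 26.5% of the charge

Next, the lag, since neither partner is in solution at the start. I read it from the mean [target] at 60.0 min: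

lag = 16.7 min
r × (time − lag) / charge = 22.8%

The rest I took as already inside r, so the larger charge merely divided the same [target]. No run moved the gas, so r by itself ranked none of the changes, and my own reckoning stopped at the amount.

The forecast gave 22.8%, alpha as the best change and 29% after eta, holding that “Dissolved substrate is probably the scarcer partner, so solubility (alpha) should help most”.

The flask gave 22.6%, epsilon as the best change and 25.4% after eta.

    dissolved substrate + target → side product (k = 0.0100 L mol⁻¹ s⁻¹)
    solid substrate ⇌ dissolved substrate, rate k2*(cs2 - [dissolved substrate]) while solid is left; crystals form when [dissolved substrate] > cs2 (solubility = 29.0 mM, k = 3.40 × 10⁻⁴ s⁻¹)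
    reagent ⇌ dormant form (K = 6.10, k = 0.00270 s⁻¹)
    dissolved substrate + reagent → target (k = 0.0820 L mol⁻¹ s⁻¹)
    gas ⇌ reagent, rate k5*(csat - [reagent]) (kL = 4.20 × 10⁻⁴ s⁻¹)

Forecast and flask parted on the best change: epsilon added 13 percentage points, theta 9.7 points, alpha 3.1 points and eta 2.8 points. At 2.00 h, [reagent] stood at 0.00702 M against a gas saturation of 29 mM. In this flask [target] rose by 0.212 mM min⁻¹ between 1.00 h and 2.00 h, against an r of 0.221 mM min⁻¹. The same reckoning on the neighbouring flask, read at 50 min, gave 7.36%, and that flask stood at 7.60%.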